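Look first at the late rows of the zeta run, where ring stops rising while substrate keeps falling.

| flask | substrate | activator | remark | time |
|---|---|---|---|---|
| delta | 20 mM | 30 mM | run made earlier |  |
| eta | 20 mM | 15 mM | run made earlier |  |
| zeta | 20 mM | 60 mM | run made earlier |  |
| amber | 20 mM | 30.0 mM (in portions, 5, over 30 min) | first portion at the start, last at 30 min | 2.5 h |
| red | 20 mM | 30.0 mM (fed, over 30 min) | all else is in the flask from the start; the feed brings no volume worth counting | 2.5 h |
| teal | 20 mM (fed, over 30 min) | 30.0 mM | all else is in the flask from the start; the feed brings no volume worth counting | 2.5 h |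
| blue | 20 mM | 30.0 mM | everything together at the start | 2.5 h |

| run | time / min | ring / % | substrate / % |
|---|---|---|---|
| delta | 8.00 | 0 | 94 |
| delta | 25.0 | 7 | 72 |
| delta | 40.0 | 7 | 62 |
| delta | 60.0 | 9 | 52 |
| delta | 90.0 | 14 | 40 |
| eta | 25.0 | 3 | 87 |
| eta | 50.0 | 2 | 75 |
| eta | 80.0 | 7 | 66 |
| eta | 90.0 | 11 | 61 |
| eta | 120 | 9 | 53 |
| zeta | 25.0 | 8 | 55 |
| zeta | 50.0 | 20 | 28 |
| zeta | 80.0 | 22 | 23 |
| zeta | 90.0 | 21 | 12 |
| zeta | 120 | 20 | 9 |

(standard deviation of a reading: 2 percentage points)

* the best flask by amount of ring, in percent of the substrate charged; "all alike" if 1.5 percentage points covers them all (amber / red / teal / blue / all alike)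
* amount of ring at the end, in percent of the substrate charged, amber
* amount of ring at the end, in percent of the substrate charged, red
* amount of ring at the end, in percent of the substrate charged, teal
* amount of ring at the end, in percent of the substrate charged, blue



In zeta, from 50.0 min to 120 min, substrate falls from 28% to 9% while ring stays near 21%. So I read a steady state, with ring lost about as fast as it is made. Divide the ring standing by the rate of substrate loss and you have a holding time, 77.4 min, a reading that carries the scatter of 2 percentage points.

But then you need the loss rate at the end. Delta has blue's charge, so take its last reading and assume one activator used per substrate. The second-order law then gives a rate constant times activator excess of 0.270 h⁻¹. For blue that leaves 25.7% of the substrate, lost at 0.105 h⁻¹. Zeta had 60 mM of activator and blue has 30.0 mM, so it is my assumption that the holding time carries over, and with it my ring for blue is 13.5%.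

The slow additions put their charge in on average 15.0 min late, so for them I reckon 28.5% of the substrate left, lost at 0.121 h⁻¹, and ring 15.6%. That puts amber, red and teal ahead of blue by 2 points, more than the margin.

The forecast differs: 17% for amber, 17% for red, 17% for teal, 17.5% for blue, so all alike. “So ring simply follows conversion.”

The flasks give 11.7% for amber, 11.7% for red, 11.7% for teal and 10.9% for blue: all alike.

    ring → over-reaction product (k = 1.10 h⁻¹)
    substrate + activator → activated form (k = 22.0 M⁻¹ h⁻¹)
    activated form → ring (k = 2.00 h⁻¹)
    substrate + activated form → open dimer (k = 82.0 M⁻¹ h⁻¹)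
    activator ⇌ dormant form (K = 0.280, k = 0.100 h⁻¹)

Ring has a half-life of 0.630 h on its way to over-reaction product, shorter than the run, and red holds 11.8% of ring at 1.25 h and 11.7% at 2.50 h. In blue, substrate is lost at 0.0972 h⁻¹ at the end, and the holding time turns that into 12.5% against the computed 10.9%.

Now take red with 80 mM of substrate, ignoring the feed: the same law and holding time give 1.43% of ring. The computed flask gives 2.43%.

(The data come from a simulation on assumed constants; noise was put on by code.)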